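The readings are calculated for substances that don't exist, noise included.

I started from the easy step, the first row of the dusk flask: after 10.0 s it held 11% side product, while target read 0%. So I took side product to form straight from substrate, growing in step with time at the very start. Target looked like a secondary product, made from something that had to build up first, so at the start I let it grow with the square of time. On that picture their ratio falls as one over time, and I carried this line on to the later times as an estimate.

| setting | dusk | flask |
|---|---|---|
| substrate | 2.8 M | 2.8 M |
| remark | the very flask that is asked about, followed so far |  |
| time |  | 3.0 min |
dusk run (percent of the substrate charged)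

| time / s | side product / % | target / % | substrate / % |
|---|---|---|---|
| 10.0 | 11 | 0 | 57 |
| 20.0 | 13 | 1 | 39 |
| 30.0 | 17 | 2 | 31 |
| 50.0 | 24 | 3 | 15 |
| 80.0 | 27 | 9 | 9 |

(scatter of a reading: 2 percentage points)
- the numbers in the tables scatter by 2 percentage points (one standard deviation)
- ratio of side product to target at 1.0 s
- ratio of side product to target at 3.0 min
- which of side product and target there is more of at 3.0 min

Averaged over the last 3 readings of the dusk flask, side product over target multiplied by elapsed time came to 298 s. I called this the catch-up time, the time at which the one-over-time line reaches a ratio of one. It was a rough reading: target read 2% at 30.0 s, with a scatter of 2 percentage points, so the late target readings are the ones to watch. The question came down to two times, this one and the asked 3.0 min. The catch-up time was longer, so I expected side product to lead, with a ratio of 298 at 1.0 s and 1.66 at 3.0 min.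

The forecast gave 370 and 1.4, higher than mine early and lower late, with side product ahead: “probably still leads, though not securely”.

The flask gave 364 and 2.15, with 30.1% side product against 14.0% target at 3.0 min.

    substrate → intermediate (k = 0.00780 s⁻¹)
    intermediate → target (k = 0.00770 s⁻¹)
    substrate → side product (k = 0.0110 s⁻¹)
    2 substrate → homo dimer (k = 0.00750 M⁻¹ s⁻¹)

In this flask, ratio times time was 364 s at 1.0 s and 387 s at 3.0 min. The neighbouring flask started with [substrate] of 0.70 M, a quarter of the charge in the asked flask. The same reckoning with 298 s gave it 1.66 at 3.0 min. It showed 365 at 1.0 s and 2.22 at 3.0 min, so ratio times time was 365 s and 400 s. It ended with 45.2% side product against 20.4% target.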